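How much target did the flask hold at 2.0 h, and which change raised it?

all flasks: catalyst 0.2 mol%
- epsilon: solid substrate 0.032 M; run made earlier
- flask: solid substrate 0.064 M; time 2.0 h

epsilon run (percent of the solid substrate charged)

| time / min | target / % | starting material / % | solid substrate / % |
|---|---|---|---|
| 3.00 | 2.6 | 29.7 | 64.2 |
| 6.00 | 6.5 | 34.3 | 50.6 |
| 10.0 | 10.2 | 34.9 | 36.3 |
| 15.0 | 18.6 | 35.1 | 19.1 |
| 20.0 | 24.0 | 34.5 | 2.8 |
| 25.0 | 29.7 | 23.5 | 0 |

(scatter of a reading: 0.5 percentage points)

- given per volume of solution although it is solid: solid substrate
- the earlier runs were read with a standard deviation of 0.5 percentage points
- at the start none of the solid substrate is in solution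
- starting material means what is dissolved; the solid is not counted in it
- starting material is what solid substrate becomes in solution
- no earlier run changes the charge of catalyst; that part of a forecast is a guess

1. amount of target at 2.0 h, in percent of the solid substrate charged
2. concentration of starting material in solution at 12 min, in percent of saturation
3. the change that raises the amount of target at 2.0 h, in percent of the solid substrate charged most ("none" if none brings more than 2 percentage points) (maple / alder / ash / none)
4. amount of target at 2.0 h, in percent of the solid substrate charged, after ash

- maple: doubling the solubility of the solid substrate, all else as stated
- alder: doubling the dissolution coefficient of the solid substrate, all else as stated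
- ash: doubling the amount of catalyst, all else as stated

My bench rule of thumb was that a percent yield carries over when everything is charged in proportion. At 25.0 min the epsilon run held 29.7% target and 23.5% starting material, with 0% solid substrate, so 46.8% had gone elsewhere. Target had therefore taken 38.8% of what was consumed. At 15.0 min that share read 40.6%, close by, although the two readings differ in dissolved level. So I took both paths to have one order in starting material; solubility and dissolution should then move the level, not the share, and I expected nothing from maple or alder. Allowing 40.0 min for the larger charge to dissolve, which is less than 2.0 h, the rule promised about that share.

But the rule has a border. Catalyst is charged per solid substrate, so the flask's catalyst concentration stood at 2.00 times that of the epsilon run. Guessing that the lost path needs no catalyst, I defined B, the selectivity factor: parts of target per part lost, per molar of catalyst, which read 9920 M⁻¹. For the flask, B gave 1.27 parts per part, a share of 55.9%. With ash it gave 71.8%, so ash was my choice.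

The forecast gave 48% (37% to 59%), 78% of saturation at 12 min, ash as best and 58% after it, saying “That is a guess, so I take middle values”.

The flask gave 56.7%, 81.0% of saturation, and 72.4% after ash, a gain of 16 percentage points against 0 points for maple and 0 points for alder.

    starting material + catalyst → catalyst + target (k = 597 M⁻¹ min⁻¹)
    starting material → side product (k = 0.0584 min⁻¹)
    solid substrate ⇌ starting material, rate k3*(cs3 - [starting material]) while solid is left; crystals form when [starting material] > cs3 (solubility = 13.0 mM, k = 0.577 min⁻¹)

Target stopped there because starting material also turned into side product: the flask without that step gave 99.8%, not 56.7%. The flask ended with 1.31 parts of target per part of side product, against 1.27 from B. With 0.016 M of solid substrate at the same loading, B gives 0.317 parts per part, a share of 24.1%; that neighbour flask gave 24.6% target and 75.3% side product.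

The earlier runs and the new flask stem from a simulated flask with made-up constants; the scatter is artificial.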